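Everything hinges on cutting the C8–C14 bond of ring C. The cut maps rings A and B, the C6 oxygen, C9 and the tertiary carbinol C13 onto (+)-larixol, whose exocyclic C8 methylene and side-chain C14=C15 alkene are joined by the C9–C11–C12–C13 tether; this is the feature the key step exploits. Hydrogen-atom transfer to the methylene creates the C8 methyl and a tertiary C8 radical, which closes ring C 6-exo onto C14 of an E-vinyl sulfone, setting C8 and C14 and leaving a sulfone at C15. The precursor is 6-O-silylated larixol with PhSO2 on C15; the oxocene is closed last by metathesis of an O13 allyl ether with a C15 methallyl chain.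

Key step: step 6

Remark on numbering: ring A is C1–C5/C10, ring B is C5–C10, ring C is C8, C9, C11–C14, and the oxocene is O–C13–C14–C15–C16–C17(CH3)=C18–C19–O. Methyl groups are named by the carbon that carries them.

Remark on the chemistry: the phenylsulfonyl group is put on C15 by osmylation and substitution, not by olefin cross-metathesis on larixol. A ruthenium carbene at C14 would be expected to ring-close onto the C8 methylene (cyclohexene formation with loss of both terminal CH2 groups). C14 in compounds 3, 4, 6 and 7 and C15 in compound 11 are carried as epimer mixtures, because steps 5 and 8 erase these centres. (+)-Larixol is taken as commercially available.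

Step 1
Reactants: 1 (+)-larixol
Product: 2 6-O-triethylsilyl-larixol
Conditions: TESCl (1.2 equiv), imidazole, DMAP (cat.), DMF, 0 °C to rt
Reagents that add atoms: triethylsilyl chloride, CC[Si](Cl)(CC)CC
Why: Chemoselective silyl ether formation, in which the secondary equatorial C6 hydroxyl reacts with TESCl/imidazole while the tertiary C13 carbinol does not; no stereocenter is formed.

Step 2
Reactants: 2 6-O-triethylsilyl-larixol
Product: 3 6-O-triethylsilyl-14,15-dihydroxy-14,15-dihydrolarixol (13,14,15-triol; both C14 epimers)
Conditions: OsO4 (2 mol%), NMO (1.1 equiv), acetone/H2O 4:1, 0 °C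
Reagents that add atoms: N-methylmorpholine N-oxide, C[N+]1([O-])CCOCC1; water, O
Why: Catalytic osmium tetroxide dihydroxylation with NMO as reoxidant should occur at the unhindered monosubstituted C14=C15 alkene and spare the C8 methylene, which is screened by the axial C10 methyl and the C9 side chain (permanganate shows the same preference in the side-chain degradation of this diene system); C14 forms as an epimer mixture that step 5 erases.

Step 3
Reactants: 3 6-O-triethylsilyl-14,15-dihydroxy-14,15-dihydrolarixol
Product: 4 15-O-p-toluenesulfonate of 3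
Conditions: TsCl (1.1 equiv), Et3N, Bu2SnO (2 mol%), CH2Cl2, 0 °C to rt
Reagents that add atoms: p-toluenesulfonyl chloride, Cc1ccc(cc1)S(Cl)(=O)=O
Why: Tin-catalysed regioselective sulfonylation of a 1,2-diol through its stannylene acetal puts the tosyl group on the primary C15 hydroxyl only and leaves the secondary C14 and tertiary C13 hydroxyls free.

Step 4
Reactants: 4 15-O-p-toluenesulfonate of 3; 5 sodium benzenesulfinate
Product: 6 6-O-triethylsilyl-14-hydroxy-15-(phenylsulfonyl)-14,15-dihydrolarixol (both C14 epimers)
Conditions: NaI (20 mol%), DMF, 70 °C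
Reagents that add atoms: none
Why: SN2 substitution at primary C15 by the sulfur of the sulfinate (S-alkylation, helped by Finkelstein exchange to the iodide) gives the sulfone without touching C13 or C14.

Step 5
Reactants: 6 6-O-triethylsilyl-14-hydroxy-15-(phenylsulfonyl)-14,15-dihydrolarixol
Product: 8 (14E)-6-O-triethylsilyl-15-(phenylsulfonyl)larixol, via C14 mesylate 7 (not isolated)
Conditions: MsCl (1.3 equiv), Et3N (4 equiv), CH2Cl2, −10 °C to rt
Reagents that add atoms: none
Why: Mesylation of the secondary C14 hydroxyl followed by E1cB elimination through the acidic α-sulfonyl hydrogens at C15 gives the conjugated vinyl sulfone in its thermodynamically preferred E geometry; C13 carries no hydrogen, so the alkene cannot move out of conjugation.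

Step 6
Reactants: 8 (14E)-6-O-triethylsilyl-15-(phenylsulfonyl)larixol
Product: 9 tricyclic 13α-hydroxy-6α-triethylsilyloxy 15-phenyl sulfone (8β-methyl, 13β-methyl, 14α-H, CH2SO2Ph on C14)
Conditions: Fe(acac)3 (30 mol%), PhSiH3 (2.5 equiv), EtOH/(CH2OH)2 5:1, degassed, 0.02 M, 60 °C
Reagents that add atoms: none
Why: Metal-hydride hydrogen-atom transfer followed by an intramolecular Giese addition, the closest known reaction type being the Fe(acac)3/PhSiH3 reductive coupling of a donor alkene with an electron-poor alkene: the iron hydride gives a hydrogen atom to the CH2 terminus of the 1,1-disubstituted C8 alkene, which creates the C8 methyl and a nucleophilic tertiary C8 radical; this radical adds to C14, the β-carbon of the vinyl sulfone, and the resulting α-sulfonyl radical is reduced by divalent iron and protonated by ethanol. Ring C (C8, C9, C11, C12, C13, C14) closes in the 6-exo-trig mode through a chair in which the new C8–C14 bond is equatorial on ring B. C8 is controlled by the axial C10 methyl and the equatorial C9–C11 bond, which allow bond formation only on the α-face, so the new methyl is β and the B/C fusion is trans. C14 is controlled by the E-vinyl sulfone lying pseudo-equatorial in that chair (C13 methyl axial, C13 hydroxyl equatorial), which gives the α-hydrogen at C14 and an equatorial CH2SO2Ph. The step needs hydrogen-atom transfer to the C8 methylene and not to the vinyl sulfone, which the low reactivity of electron-poor alkenes toward the iron hydride secures, and it needs cyclisation to outrun reduction of the radical, which the activated acceptor and dilution secure; the tertiary C13 carbinol is a spectator and keeps the configuration of larixol.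

Step 7
Reactants: 9 tricyclic 13α-hydroxy-6α-triethylsilyloxy 15-phenyl sulfone; 10 3-bromo-2-methylprop-1-ene (methallyl bromide)
Product: 11 C15-methallylated sulfone (C15 bears SO2Ph and CH2C(CH3)=CH2; both C15 epimers)
Conditions: n-BuLi (2.2 equiv), THF, −78 °C; then 10 (1.5 equiv), DMPU, −78 to 0 °C
Reagents that add atoms: none
Why: Alkylation of an α-sulfonyl carbanion, in which the dianion (O13 alkoxide and C15 carbanion) reacts at carbon with the allylic bromide by SN2 because the lithium alkoxide is a far poorer nucleophile; C15 forms as an epimer mixture that step 8 erases.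

Step 8
Reactants: 11 C15-methallylated sulfone
Product: 12 tricyclic 13α-ol with a 3-methylbut-3-enyl chain on C14 (C15H2–C16H2–C17(CH3)=CH2) and 6α-OTES
Conditions: Na/Hg (6% Na), Na2HPO4, MeOH/THF, −20 °C to rt
Reagents that add atoms: none
Why: Reductive desulfonylation by single-electron transfer from sodium amalgam replaces the C15–S bond by C–H and removes the C15 stereocenter; the isolated 1,1-disubstituted alkene, the silyl ether and the carbinol are inert to buffered Na/Hg.

Step 9
Reactants: 12 tricyclic 13α-ol with a 3-methylbut-3-enyl chain on C14; 13 allyl bromide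
Product: 14 13-O-allyl ether of 12
Conditions: KH (3 equiv), 18-crown-6 (cat.), THF, 0 °C; then 13 (5 equiv), rt
Reagents that add atoms: none
Why: Williamson ether synthesis, in which the potassium alkoxide of the tertiary equatorial C13 carbinol is alkylated at oxygen by the unhindered allylic bromide; no bond to C13 is broken, so its configuration is kept.

Step 10
Reactants: 14 13-O-allyl ether of 12
Product: 15 6-O-triethylsilyl ether of the target oxocene
Conditions: second-generation Grubbs catalyst (10 mol%), 1,4-benzoquinone (20 mol%), CH2Cl2 (2 mM), 40 °C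
Reagents that add atoms: none
Why: Ring-closing olefin metathesis between the O13 allyl group and the C17 methylidene forms the C17=C18 bond of the eight-membered ring; the trans-diequatorial O13 and C15 substituents on chair ring C and the geminal C13 methyl hold the two alkenes close, and an eight-membered ring can hold only the Z alkene.

Step 11
Reactants: 15 6-O-triethylsilyl ether of the target oxocene
Product: 16 CNP0179324.1 (target)
Conditions: TBAF, THF, rt
Reagents that add atoms: none
Why: Fluoride-mediated cleavage of the silyl ether, driven by the strong Si–F bond, frees the 6α-hydroxyl without touching the allylic ether or the trisubstituted alkene.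

Compound list
1 | (+)-larixol (labdane; 6α-OH, exocyclic C8 methylene, 9β side chain CH2CH2C(CH3)(OH)CH=CH2, 13S) | C=C[C@](O)(C)CC[C@@H]1[C@@]2(C)CCCC(C)(C)[C@@H]2[C@@H](O)CC1=C | starting material
2 | 6-O-triethylsilyl-larixol | C=C[C@](O)(C)CC[C@@H]1[C@@]2(C)CCCC(C)(C)[C@@H]2[C@@H](O[Si](CC)(CC)CC)CC1=C | intermediate
3 | 6-O-triethylsilyl-14,15-dihydroxy-14,15-dihydrolarixol (C14 epimers) | OCC(O)[C@](O)(C)CC[C@@H]1[C@@]2(C)CCCC(C)(C)[C@@H]2[C@@H](O[Si](CC)(CC)CC)CC1=C | intermediate
4 | 15-O-p-toluenesulfonate of 3 (C14 epimers) | Cc1ccc(cc1)S(=O)(=O)OCC(O)[C@](O)(C)CC[C@@H]1[C@@]2(C)CCCC(C)(C)[C@@H]2[C@@H](O[Si](CC)(CC)CC)CC1=C | intermediate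
5 | sodium benzenesulfinate | [Na+].[O-]S(=O)c1ccccc1 | starting material
6 | 6-O-triethylsilyl-14-hydroxy-15-(phenylsulfonyl)-14,15-dihydrolarixol (C14 epimers) | O=S(=O)(c1ccccc1)CC(O)[C@](O)(C)CC[C@@H]1[C@@]2(C)CCCC(C)(C)[C@@H]2[C@@H](O[Si](CC)(CC)CC)CC1=C | intermediate
7 | 14-O-methanesulfonate of 6 (C14 epimers) | O=S(=O)(c1ccccc1)CC(OS(C)(=O)=O)[C@](O)(C)CC[C@@H]1[C@@]2(C)CCCC(C)(C)[C@@H]2[C@@H](O[Si](CC)(CC)CC)CC1=C | intermediate (not isolated)
8 | (14E)-6-O-triethylsilyl-15-(phenylsulfonyl)larixol | O=S(=O)(c1ccccc1)/C=C/[C@](O)(C)CC[C@@H]1[C@@]2(C)CCCC(C)(C)[C@@H]2[C@@H](O[Si](CC)(CC)CC)CC1=C | intermediate (precursor of the key step)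
9 | tricyclic 13α-hydroxy-6α-triethylsilyloxy 15-phenyl sulfone (trans-anti-trans rings A/B/C, 8β-methyl, 13β-methyl, 14α-H) | O[C@@]1(C)CC[C@@H]2[C@@]3(C)CCCC(C)(C)[C@@H]3[C@@H](O[Si](CC)(CC)CC)C[C@@]2(C)[C@@H]1CS(=O)(=O)c1ccccc1 | intermediate (product of the key step)
10 | 3-bromo-2-methylprop-1-ene (methallyl bromide) | C=C(C)CBr | starting material
11 | C15-methallylated sulfone (C15 epimers) | O[C@@]1(C)CC[C@@H]2[C@@]3(C)CCCC(C)(C)[C@@H]3[C@@H](O[Si](CC)(CC)CC)C[C@@]2(C)[C@@H]1C(CC(C)=C)S(=O)(=O)c1ccccc1 | intermediate
12 | tricyclic 13α-ol with 3-methylbut-3-enyl on C14 and 6α-OTES | O[C@@]1(C)CC[C@@H]2[C@@]3(C)CCCC(C)(C)[C@@H]3[C@@H](O[Si](CC)(CC)CC)C[C@@]2(C)[C@@H]1CCC(C)=C | intermediate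
13 | allyl bromide | C=CCBr | starting material
14 | 13-O-allyl ether of 12 | C=CCO[C@@]1(C)CC[C@@H]2[C@@]3(C)CCCC(C)(C)[C@@H]3[C@@H](O[Si](CC)(CC)CC)C[C@@]2(C)[C@@H]1CCC(C)=C | intermediate
15 | 6-O-triethylsilyl ether of the target oxocene (Z-C17=C18) | C/C1=C/CO[C@@]2(C)CC[C@@H]3[C@@]4(C)CCCC(C)(C)[C@@H]4[C@@H](O[Si](CC)(CC)CC)C[C@@]3(C)[C@@H]2CC1 | intermediate
16 | CNP0179324.1 (6α-OH, 5α-H, 8β-methyl, 9α-H, 10β-methyl, 13β-methyl with 13α-O, 14α-H, Z-C17=C18 oxocene) | C/C1=C/CO[C@@]2(C)CC[C@@H]3[C@@]4(C)CCCC(C)(C)[C@@H]4[C@@H](O)C[C@@]3(C)[C@@H]2CC1 | target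

Total step count: 11. Longest linear sequence: 11 steps (1 to 16).

Steps most likely to fail

Step 6. The tertiary C8 radical may be reduced, or oxidised and captured by O13, faster than it cyclises, or the vinyl sulfone may add through a boat so that facial control at C14 is poor. The fallback sets out from 8 and generates the same radical without a hydride source. Buffered mCPBA (NaHCO3, CH2Cl2, 0 °C) should epoxidise only the electron-rich C8 methylene to give the C8 spiro-epoxide F1. Cp2TiCl (from Cp2TiCl2 and Zn dust, THF, rt) should then open the epoxide homolytically by trivalent titanium (Nugent–RajanBabu reaction), and the tertiary radical should close 6-exo onto the vinyl sulfone to give the C8 hydroxymethyl tricycle F2. 1,1'-Thiocarbonyldiimidazole with DMAP should convert the primary hydroxyl into the imidazolylthiocarbonate F3. Barton–McCombie deoxygenation (Bu3SnH, AIBN, toluene, 110 °C) should then turn the CH2O group into the C8 methyl, and the route is rejoined at 9.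

Step 10. Intermolecular metathesis of the unhindered allyl ether, or isomerisation of that ether to a propenyl ether, may outrun closure onto the hindered 1,1-disubstituted alkene. The fallback sets out from 14 and forms the same C17=C18 bond by reductive carbonyl coupling. Ozonolysis of both terminal alkenes (O3, CH2Cl2/MeOH, −78 °C; then Me2S) should give the keto aldehyde F4. Intramolecular McMurry coupling with low-valent titanium (TiCl3·1.5DME, zinc–copper couple, DME, reflux, slow addition) should join the aldehyde and ketone carbons to the Z-trisubstituted alkene, and the route is rejoined at 15.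

Step 2. Osmylation may also attack the C8 methylene, so that chemoselectivity between the two alkenes is lost and over-oxidised polyols form. The fallback sets out from 2 and uses delivery of the oxidant by the neighbouring hydroxyl. Hydroxyl-directed epoxidation of the allylic C14=C15 alkene with VO(acac)2 and t-BuOOH (toluene, rt) should give the 14,15-epoxide F5. Opening of the epoxide at terminal C15 with sodium benzenesulfinate 5 (DMF/H2O, 80 °C) should give the hydroxy sulfone, and the route is rejoined at 6, bypassing 3 and 4.

Further compounds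
F1 | step 6 | C8 spiro-epoxide of 8 (either epoxide epimer) | O=S(=O)(c1ccccc1)/C=C/[C@](O)(C)CC[C@@H]1[C@@]2(C)CCCC(C)(C)[C@@H]2[C@@H](O[Si](CC)(CC)CC)CC13CO3
F2 | step 6 | analogue of 9 with CH2OH in place of the C8 methyl | O[C@@]1(C)CC[C@@H]2[C@@]3(C)CCCC(C)(C)[C@@H]3[C@@H](O[Si](CC)(CC)CC)C[C@@]2(CO)[C@@H]1CS(=O)(=O)c1ccccc1
F3 | step 6 | O-(imidazol-1-ylthiocarbonyl) derivative of F2 at the primary hydroxyl | O[C@@]1(C)CC[C@@H]2[C@@]3(C)CCCC(C)(C)[C@@H]3[C@@H](O[Si](CC)(CC)CC)C[C@@]2(COC(=S)n4ccnc4)[C@@H]1CS(=O)(=O)c1ccccc1
F4 | step 10 | keto aldehyde from 14 (O13–CH2–CHO and C16–C(=O)CH3) | O=CCO[C@@]1(C)CC[C@@H]2[C@@]3(C)CCCC(C)(C)[C@@H]3[C@@H](O[Si](CC)(CC)CC)C[C@@]2(C)[C@@H]1CCC(C)=O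
F5 | step 2 | 14,15-epoxide of 2 (C14 epimers) | C1OC1[C@](O)(C)CC[C@@H]1[C@@]2(C)CCCC(C)(C)[C@@H]2[C@@H](O[Si](CC)(CC)CC)CC1=C
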